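**Time of reading.** At 2.0 min I had to read north-east, south-east and north, each charged with X and the catalyst L.

the same everywhere: L 2.5 µM

| run | X | remark | time |
|---|---|---|---|
| birch | 0.25 mM | run made earlier |  |
| elm | 0.29 mM | run made earlier |  |
| ash | 0.47 mM | run made earlier |  |
| north-east | 0.20 mM |  | 2.0 min |
| south-east | 0.30 mM |  | 2.0 min |
| north | 0.50 mM |  | 2.0 min |

- birch (time / s: E / %, X / %): 10.0: 13, 84; 30.0: 39, 53; 60.0: 66, 31; 80.0: 80, 22; 120: 92, 9
- elm (time / s: E / %, X / %): 10.0: 14, 86; 30.0: 35, 63; 60.0: 60, 36; 80.0: 71, 26; 120: 85, 13
- ash (time / s: E / %, X / %): 25.0: 21, 79; 50.0: 33, 65; 80.0: 40, 56; 90.0: 41, 59; 120: 46, 52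

(readings scatter by 1.5 percentage points)

- a reading or a percentage of E counts all its forms, free or not
- the concentration of E that is asked is that of its free form alone
- "hardly changes" means that all values lie within two and a half points (for a concentration: within two and a half percent of the largest)

- [E] (only what is free in solution) at the end for north-east, south-east, north, in this order
- the course of these numbers from the first flask to the last (falls, then rises / rises, then falls / falls all the way / hardly changes / rises all the way)

**Turnovers asked.** At that same time, 120 s, birch held 92% E, but ash held 46% and had been creeping since 80.0 s. So I counted turnovers: X charged over L charged. Ash asked 188 of each catalyst and had given 86.5, its turnover number so far.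

**The budget.** I supposed that each turnover risks the catalyst in proportion to the concentration of X still present, that is, the charge of X times the fraction left. With L held at 2.5 µM, the share lost is then the square of turnovers asked over a budget, times one minus the square of the fraction left. Setting that share to one for ash, as a reading, gave a budget of 158, the turnovers asked at which the catalyst lasts just until the last X is used. The ratio of turnovers asked to budget is my one number: below one a flask runs on, above one it stops. For north it was 1.26, so I expected it to stop with 61.2% of its X left.

**One number enough?** Elm's ratio was 0.733, and its X fell to 13%, as the ratio allows. But the ratio tells where a flask stops, not how soon. For south-east I therefore borrowed elm's clock, about 85% E, and for north-east birch's, about 92%.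

**The forecast.** It gave 0.188 mM, 0.25 mM and 0.208 mM, rises, then falls: “The catalyst is probably being killed at high X, with a steep dependence on X.” For north I reckoned less, 0.194 mM.

**The row.** The flasks gave 0.189 mM, 0.251 mM and 0.199 mM, rises, then falls, and north kept 59% of its X.

    X + D → Q (k = 161 /M/s)
    J → D (k = 15.2 /s)
    X + Z ⇌ J (K = 2100 /M, k = 31600 /M/s)
    L → Z (k = 0.679 /s)
    D → Z + E (k = 5.40 /s)
    G ⇌ E, rate k6*(cs6 - [E]) while solid is left; crystals form when [E] > cs6 (solubility = 0.400 mM, k = 1.85 /s)

**The reason.** With the step X + D → Q taken away, free E at the end of north stood at 0.401 mM instead of 0.199 mM, the largest single effect. For south-east the budget gave a lost share of 56.1%, and at 2.00 min that flask held 51.5% of its catalyst as Q, each Q counted as the two it holds.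

(The readings are calculated from invented constants; the scatter is artificial.)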